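**Retrosynthetic overview** (compound numbers are those of the forward route below)
1. Target acid ⇐ ester saponification and selective hydrogenation of C3=C4 of an (R)-2H-chromene methyl ester.
2. Pyran ring (the only ring made, closed last) ⇐ chiral-acid-catalysed dehydration of an o-hydroxybenzyl (E)-allylic alcohol to a dearomatised vinyl o-quinone methide, then enantioselective oxa-6π ring closure (O1–C2 bond, sets C2).
3. That carbinol ⇐ C4–C4a bond from the aryl Grignard of 4-iodoorcinol (orcinol + ICl) and a (2E)-enal.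
4. Enal ⇐ (2E,6E)-farnesol: terminal bromohydrin/epoxide, periodate cleavage, Still–Gennari (2Z) olefination, MnO2.
5. The benzene ring is bought as orcinol; the farnesol 2E geometry becomes the fixed alkene geometry of the o-quinone methide.

Assumption: orcinol, (2E,6E)-farnesol (≥96 % E,E) and phosphonate 7 are purchased; which antipode of the acid catalyst in step 7 gives (R) cannot be predicted and is fixed by one test run.

Step 1
Reactants: 1 orcinol (5-methylbenzene-1,3-diol)
Product: 2 4-iodo-5-methylbenzene-1,3-diol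
Conditions: ICl (1.0 equiv), Et2O, 0 °C
Reagents that add atoms: iodine monochloride, ClI
Why: Electrophilic aromatic iodination under non-basic conditions is expected to go para to one OH and ortho to the other (C4, the position that also takes formyl and acyl electrophiles), whereas the C2 isomer is the product of the I2/NaHCO3 phenoxide protocol.

Step 2
Reactants: 3 (2E,6E)-farnesol
Product: 5 (2E,6E)-9-(3,3-dimethyloxiran-2-yl)-3,7-dimethylnona-2,6-dien-1-ol, via bromohydrin 4 (not isolated)
Conditions: NBS (1.05 equiv), THF/H2O 2:1, 0 °C; then K2CO3, MeOH, rt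
Reagents that add atoms: water, O; N-bromosuccinimide, O=C1CCC(=O)N1Br (its Br is carried only in 4)
Why: van Tamelen terminal functionalisation: in aqueous THF the remote 10,11-alkene is the most accessible site for bromonium formation (the 2,3-alkene is deactivated by the allylic OH), water opens at the tertiary carbon and base closes the bromohydrin to the epoxide; the racemic C10 centre is destroyed in step 3.

Step 3
Reactants: 5 (2E,6E)-9-(3,3-dimethyloxiran-2-yl)-3,7-dimethylnona-2,6-dien-1-ol
Product: 6 (4E,8E)-10-hydroxy-4,8-dimethyldeca-4,8-dienal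
Conditions: H5IO6 (1.2 equiv), THF/Et2O, 0 °C
Reagents that add atoms: none
Why: Periodic acid hydrolyses the trisubstituted epoxide to the glycol in situ and cleaves it (Malaprade-type glycol cleavage) to the aldehyde and acetone without touching the alkenes or the allylic alcohol.

Step 4
Reactants: 6 (4E,8E)-10-hydroxy-4,8-dimethyldeca-4,8-dienal; 7 methyl 2-[bis(2,2,2-trifluoroethoxy)phosphoryl]propanoate
Product: 8 methyl (2Z,6E,10E)-12-hydroxy-2,6,10-trimethyldodeca-2,6,10-trienoate
Conditions: 7 (1.2 equiv), KHMDS (1.15 equiv), 18-crown-6, THF, −78 °C; then 6, −78 °C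
Reagents that add atoms: methyl 2-[bis(2,2,2-trifluoroethoxy)phosphoryl]propanoate (compound 7), COC(=O)C(C)P(=O)(OCC(F)(F)F)OCC(F)(F)F
Why: Still–Gennari variant of the Horner–Wadsworth–Emmons olefination: the electron-poor phosphonate with a dissociated potassium counter-ion eliminates under kinetic control to the (Z)-2-methyl-2-enoate (typically ≥20:1), and the preformed phosphonate anion is too weak a base to disturb the free OH.

Step 5
Reactants: 8 methyl (2Z,6E,10E)-12-hydroxy-2,6,10-trimethyldodeca-2,6,10-trienoate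
Product: 9 methyl (2Z,6E,10E)-2,6,10-trimethyl-12-oxododeca-2,6,10-trienoate
Conditions: activated MnO2 (15 equiv), CH2Cl2, rt
Reagents that add atoms: none
Why: MnO2 is a chemoselective allylic alcohol oxidation that stops at the enal and keeps the 10E geometry, which later decides which enantiomer the ring closure gives.

Step 6
Reactants: 2 4-iodo-5-methylbenzene-1,3-diol; 9 methyl (2Z,6E,10E)-2,6,10-trimethyl-12-oxododeca-2,6,10-trienoate
Product: 11 methyl (2Z,6E,10E)-12-(2,4-dihydroxy-6-methylphenyl)-12-hydroxy-2,6,10-trimethyldodeca-2,6,10-trienoate, via arylmagnesium species 10 (not isolated)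
Conditions: 2, MeMgCl (2.0 equiv), LiCl, THF, −20 °C; iPrMgCl·LiCl (1.1 equiv), 0 °C → rt; then 9, −78 → −30 °C; cold pH 7 buffer, Florisil plug, concentrate ≤0 °C, use at once
Reagents that add atoms: none
Why: Iodine–magnesium exchange on the preformed bis(magnesium phenoxide) (Knochel-type magnesiation of unprotected halophenols) gives the aryl Grignard at the future C4a, and its 1,2-addition to the β,β-disubstituted enal, faster than attack on the hindered conjugated ester, forms the C4–C4a bond; the carbinol centre is racemic and is erased in step 7.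

Step 7
Reactants: 11 methyl (2Z,6E,10E)-12-(2,4-dihydroxy-6-methylphenyl)-12-hydroxy-2,6,10-trimethyldodeca-2,6,10-trienoate
Product: 13 methyl (2Z,6E)-9-[(2R)-7-hydroxy-2,5-dimethyl-2H-chromen-2-yl]-2,6-dimethylnona-2,6-dienoate, via o-quinone methide 12 (not isolated)
Conditions: 3,3′-bis(2,4,6-triisopropylphenyl)-BINOL N-triflylphosphoramide (5 mol %, with the enantiomer chosen for the 2R product), 4 Å MS, toluene (0.02 M), −78 °C; Et3N quench at −78 °C; keep 13 cold and dark
Reagents that add atoms: none
Why: Proposed new method: the chiral acid ionises the benzylic/allylic C–OH (activated by the o- and p-OH) at −78 °C to the dearomatised vinyl o-quinone methide 12, held as an H-bonded contact ion pair with the chiral anion; because its 10E alkene geometry is fixed, the methyl-versus-chain problem reduces to the helical sense of the disrotatory oxa-6π closure, which the catalyst controls from the C=O/OH terminus, so that O1–C2 forms as R while the ring rearomatises; the closest known reaction types are the chiral N-triflylphosphoramide (contact-ion-pair) cyclisation of o-hydroxyaryl allylic alcohols to 2,2-disubstituted 2H-chromenes and chiral-phosphoric-acid catalysis of o-quinone methides.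

Step 8
Reactants: 13 methyl (2Z,6E)-9-[(2R)-7-hydroxy-2,5-dimethyl-2H-chromen-2-yl]-2,6-dimethylnona-2,6-dienoate
Product: 14 methyl (2Z,6E)-9-[(2R)-7-hydroxy-2,5-dimethyl-3,4-dihydro-2H-chromen-2-yl]-2,6-dimethylnona-2,6-dienoate
Conditions: H2 (1 atm), RhCl(PPh3)3 (5 mol %), PhH/EtOH 1:1, rt
Reagents that add atoms: none
Why: Homogeneous hydrogenation with Wilkinson's catalyst is sterically governed and saturates the cis-disubstituted C3=C4 bond while leaving the trisubstituted alkenes (including the Z-enoate) alone, as in the classical selective 1,2-reduction of steroidal 1,4-dien-3-ones next to a quaternary carbon; C2 is not involved.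

Step 9
Reactants: 14 methyl (2Z,6E)-9-[(2R)-7-hydroxy-2,5-dimethyl-3,4-dihydro-2H-chromen-2-yl]-2,6-dimethylnona-2,6-dienoate
Product: 15 (2Z,6E)-9-[(2R)-7-hydroxy-2,5-dimethyl-3,4-dihydro-2H-chromen-2-yl]-2,6-dimethylnona-2,6-dienoic acid
Conditions: LiOH·H2O (5 equiv), degassed THF/MeOH/H2O 3:1:1, rt; then 1 M HCl to pH 3
Reagents that add atoms: lithium hydroxide, [Li+].[OH-]
Why: Saponification of the methyl ester with LiOH near room temperature hydrolyses (Z)-2-methyl-2-enoates without Z-to-E isomerisation, and the chromane ether and its stereocentre are inert to these conditions.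

**Compound list**
1 | orcinol (5-methylbenzene-1,3-diol) | Cc1cc(O)cc(O)c1 | starting material
2 | 4-iodo-5-methylbenzene-1,3-diol | Cc1cc(O)cc(O)c1I | intermediate
3 | (2E,6E)-farnesol | CC(C)=CCC/C(C)=C/CC/C(C)=C/CO | starting material
4 | (2E,6E)-10-bromo-3,7,11-trimethyldodeca-2,6-diene-1,11-diol (racemic, not isolated) | CC(C)(O)C(Br)CC/C(C)=C/CC/C(C)=C/CO | intermediate
5 | (2E,6E)-9-(3,3-dimethyloxiran-2-yl)-3,7-dimethylnona-2,6-dien-1-ol (10,11-epoxyfarnesol, racemic) | CC1(C)OC1CC/C(C)=C/CC/C(C)=C/CO | intermediate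
6 | (4E,8E)-10-hydroxy-4,8-dimethyldeca-4,8-dienal | O=CCC/C(C)=C/CC/C(C)=C/CO | intermediate
7 | methyl 2-[bis(2,2,2-trifluoroethoxy)phosphoryl]propanoate | COC(=O)C(C)P(=O)(OCC(F)(F)F)OCC(F)(F)F | starting material
8 | methyl (2Z,6E,10E)-12-hydroxy-2,6,10-trimethyldodeca-2,6,10-trienoate | COC(=O)/C(C)=C\CC/C(C)=C/CC/C(C)=C/CO | intermediate
9 | methyl (2Z,6E,10E)-2,6,10-trimethyl-12-oxododeca-2,6,10-trienoate | COC(=O)/C(C)=C\CC/C(C)=C/CC/C(C)=C/C=O | intermediate
10 | [2,4-bis(chloromagnesiooxy)-6-methylphenyl]magnesium chloride (not isolated) | Cc1cc(O[Mg]Cl)cc(O[Mg]Cl)c1[Mg]Cl | intermediate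
11 | methyl (2Z,6E,10E)-12-(2,4-dihydroxy-6-methylphenyl)-12-hydroxy-2,6,10-trimethyldodeca-2,6,10-trienoate (racemic at C12) | COC(=O)/C(C)=C\CC/C(C)=C/CC/C(C)=C/C(O)c1c(C)cc(O)cc1O | intermediate
12 | methyl (2Z,6E,10E)-12-[(1Z)-4-hydroxy-2-methyl-6-oxocyclohexa-2,4-dien-1-ylidene]-2,6,10-trimethyldodeca-2,6,10-trienoate (o-quinone methide, not isolated) | COC(=O)/C(C)=C\CC/C(C)=C/CC/C(C)=C/C=C1/C(C)=CC(O)=CC1=O | intermediate
13 | methyl (2Z,6E)-9-[(2R)-7-hydroxy-2,5-dimethyl-2H-chromen-2-yl]-2,6-dimethylnona-2,6-dienoate | COC(=O)/C(C)=C\CC/C(C)=C/CC[C@]1(C)C=Cc2c(C)cc(O)cc2O1 | intermediate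
14 | methyl (2Z,6E)-9-[(2R)-7-hydroxy-2,5-dimethyl-3,4-dihydro-2H-chromen-2-yl]-2,6-dimethylnona-2,6-dienoate | COC(=O)/C(C)=C\CC/C(C)=C/CC[C@]1(C)CCc2c(C)cc(O)cc2O1 | intermediate
15 | (2Z,6E)-9-[(2R)-7-hydroxy-2,5-dimethyl-3,4-dihydro-2H-chromen-2-yl]-2,6-dimethylnona-2,6-dienoic acid (CNP0244790.1) | C/C(=C/CC/C(C)=C/CC[C@]1(C)CCc2c(C)cc(O)cc2O1)C(=O)O | target

**Step count:** 9 steps in total. Longest linear sequence: 8 steps (3 → 5 → 6 → 8 → 9 → 11 → 13 → 14 → 15); the arene branch is 1 step.

**Steps most likely to fail and their fallbacks**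

The asymmetric ring closure (step 7) is the least certain: the level and sense of induction are untested for a methyl/alkyl pair, and the ee is also capped by the 2E purity of the farnesol and by any E/Z leakage in the cation. The fallback sets out from 11 and gives up catalytic induction. A catalytic amount of PPTS in CH2Cl2 at 0 °C closes 11 to the racemic methyl (2Z,6E)-9-(7-hydroxy-2,5-dimethyl-2H-chromen-2-yl)-2,6-dimethylnona-2,6-dienoate F1. Preparative SFC on a polysaccharide chiral phase then delivers 13, where the route is rejoined. The unwanted methyl (2Z,6E)-9-[(2S)-7-hydroxy-2,5-dimethyl-2H-chromen-2-yl]-2,6-dimethylnona-2,6-dienoate F2 is re-equilibrated to F1 with PPTS at room temperature (ring opening to 12 and reclosure) and recycled.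

The aryl Grignard addition (step 6) may fail because the triply magnesiated, very electron-rich arene exchanges slowly or precipitates, and because 11 is extremely acid-labile. The fallback sets out from 2 and uses a protecting-group approach. TESCl/imidazole in DMF gives [(4-iodo-5-methyl-1,3-phenylene)bis(oxy)]bis(triethylsilane) F3. iPrMgCl·LiCl in THF converts it into the ordinary mono-Grignard [2,4-bis(triethylsilyloxy)-6-methylphenyl]magnesium chloride F4. Addition to 9 at −78 °C gives the base-stable, chromatographable methyl (2Z,6E,10E)-12-[2,4-bis(triethylsilyloxy)-6-methylphenyl]-12-hydroxy-2,6,10-trimethyldodeca-2,6,10-trienoate F5. K2CO3/MeOH at 0 °C with a pH 7 quench frees the phenols immediately before the ring closure, rejoining the route at 11.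

The iodination (step 1) may give the 2-iodo isomer or di-iodide instead of clean C4 substitution. The fallback sets out from 1 and uses steric direction. TBSCl/imidazole gives [(5-methyl-1,3-phenylene)bis(oxy)]bis(tert-butyldimethylsilane) F6, whose position between the two bulky silyl ethers is shielded. NIS in MeCN at 0 °C then iodinates between OTBS and CH3 (as for 3,5-dimethoxytoluene) to [(4-iodo-5-methyl-1,3-phenylene)bis(oxy)]bis(tert-butyldimethylsilane) F7. TBAF in THF returns the route to 2.

**Further compounds**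
F1 | step 7 | methyl (2Z,6E)-9-(7-hydroxy-2,5-dimethyl-2H-chromen-2-yl)-2,6-dimethylnona-2,6-dienoate (racemate) | COC(=O)/C(C)=C\CC/C(C)=C/CCC1(C)C=Cc2c(C)cc(O)cc2O1
F2 | step 7 | methyl (2Z,6E)-9-[(2S)-7-hydroxy-2,5-dimethyl-2H-chromen-2-yl]-2,6-dimethylnona-2,6-dienoate | COC(=O)/C(C)=C\CC/C(C)=C/CC[C@@]1(C)C=Cc2c(C)cc(O)cc2O1
F3 | step 6 | [(4-iodo-5-methyl-1,3-phenylene)bis(oxy)]bis(triethylsilane) | Cc1cc(O[Si](CC)(CC)CC)cc(O[Si](CC)(CC)CC)c1I
F4 | step 6 | [2,4-bis(triethylsilyloxy)-6-methylphenyl]magnesium chloride | Cc1cc(O[Si](CC)(CC)CC)cc(O[Si](CC)(CC)CC)c1[Mg]Cl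
F5 | step 6 | methyl (2Z,6E,10E)-12-[2,4-bis(triethylsilyloxy)-6-methylphenyl]-12-hydroxy-2,6,10-trimethyldodeca-2,6,10-trienoate | COC(=O)/C(C)=C\CC/C(C)=C/CC/C(C)=C/C(O)c1c(C)cc(O[Si](CC)(CC)CC)cc1O[Si](CC)(CC)CC
F6 | step 1 | [(5-methyl-1,3-phenylene)bis(oxy)]bis(tert-butyldimethylsilane) | Cc1cc(O[Si](C)(C)C(C)(C)C)cc(O[Si](C)(C)C(C)(C)C)c1
F7 | step 1 | [(4-iodo-5-methyl-1,3-phenylene)bis(oxy)]bis(tert-butyldimethylsilane) | Cc1cc(O[Si](C)(C)C(C)(C)C)cc(O[Si](C)(C)C(C)(C)C)c1I
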